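**The vessel.** The vessel was closed, stirred and held at one temperature. The steps under discussion had L and E giving X, X giving G and Z, and G with Z giving D.

| flask | L | E | remark | time |
|---|---|---|---|---|
| epsilon | 0.0042 M | 0.0156 M | run made earlier |  |
| beta | 0.024 M | 0.0156 M | run made earlier |  |
| gamma | 0.077 M | 0.0156 M | run made earlier |  |
| dusk | 0.0060 M | 0.0156 M |  | 8.0 min |
| dawn | 0.012 M | 0.0156 M |  | 8.0 min |
| noon | 0.025 M | 0.0156 M |  | 8.0 min |
| summer | 0.050 M | 0.0156 M |  | 8.0 min |
| winter | 0.10 M | 0.0156 M |  | 8.0 min |

| run | time / min | X / % | G / % |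
|---|---|---|---|
| epsilon | 1.50 | 5.2 | 26.7 |
| epsilon | 3.00 | 4.6 | 52.0 |
| epsilon | 5.00 | 4.2 | 67.8 |
| epsilon | 6.00 | 3.3 | 72.5 |
| epsilon | 8.00 | 1.3 | 78.2 |
| beta | 1.50 | 4.2 | 23.9 |
| beta | 3.00 | 3.6 | 35.3 |
| beta | 5.00 | 2.2 | 40.4 |
| beta | 6.00 | 2.4 | 39.6 |
| beta | 8.00 | 0.6 | 38.3 |
| gamma | 0.667 | 4.9 | 6.3 |
| gamma | 2.00 | 1.3 | 16.2 |
| gamma | 4.00 | 0.1 | 14.7 |
| gamma | 6.00 | 1.8 | 13.3 |
| gamma | 8.00 | 0 | 12.1 |

(each reading ± 1 percentage point)

- the numbers in the tables scatter by 1 percentage point (one standard deviation)
- steps under discussion: L + E <-> X; X <-> G + Z; G + Z -> D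
- "hardly changes" means that all values lie within two and a half points (for a concentration: within two and a half percent of the largest)

* [X] at the end for dusk, dawn, noon, summer, winter, in this order
* the shape of the row from first to last (falls all the way / rises, then falls / hardly changes / rises all the way / falls, then rises)

**An odd pair.** Gamma held 18.3 times the L of epsilon. Yet gamma's last reading put G at 12.1% of its L, and epsilon's at 78.2% of its L.

**Counting turnovers.** I first read a rate from epsilon. There E was in excess, so I treated L as falling in a roughly pseudo-first-order way. After 3.00 min, G and X together held 56.6% of the L. That gave 0.297 M⁻¹ s⁻¹, the turnover constant: multiplied by the L present and the time, it counts the lifetimes of E that have passed. The fraction of E left is then the exponential of minus that count.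

**The pair cleared.** In gamma, taking L at its charge, I reckoned the count at 2.00 min as 2.75, so by my estimate 93.6% of the E had reacted. But the E charge was 20.3% of the L charge. So I estimated the turnover of L in gamma at about 19.0%, and G and X read 17.5%. In gamma E was the limiting reagent, so the low percentage was a share of a large L charge.

**My reckoning.** L and E together feed X. While the count is low, more L feeds more X at the same E. At a high count E falls away exponentially. Taking L at its charge, I reckoned the count over 8.0 min as 0.856 for dusk and 14.3 for winter. So I expected the row to rise, then fall, turning between dawn and noon, near equal charges, where the count is 2.23.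

**The forecast.** It gave 7.000 × 10⁻⁵ M, 1.600 × 10⁻⁴ M, 2.000 × 10⁻⁴ M, 1.700 × 10⁻⁴ M and 1.200 × 10⁻⁴ M, so the row rises, then falls, “though the high-L end is uncertain”.

**The flask.** The row was 1.00 × 10⁻⁴ M, 2.16 × 10⁻⁴ M, 2.87 × 10⁻⁴ M, 1.78 × 10⁻⁴ M and 1.45 × 10⁻⁴ M: it rises, then falls.

    L + E ⇌ X (K = 480 M⁻¹, k = 0.340 M⁻¹ s⁻¹)
    X ⇌ G + Z (K = 0.530 M, k = 0.0500 s⁻¹)
    G + Z → D (k = 0.130 M⁻¹ s⁻¹)

At noon the forecast's 2.000 × 10⁻⁴ M stood lower than the 2.87 × 10⁻⁴ M found. In noon, taking L midway between charge and rest, the count 2.56 gives 7.73% of the E charge left, and the flask held 9.76%. In summer, reckoned the same way, the count 6.03 gives 0.241%, and the flask held 0.351%. In dusk, X and G + Z relaxed by that step alone, both ways together, with a half-life of 0.227 min at the asked time, far shorter than the 8.0 min of the run. At 8.00 min dusk held G at 72.5% and X at 1.67% of the L charged.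

(The earlier runs and the new flask stem from a simulated flask from invented constants; the scatter is artificial.)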